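**Plan**

- Cuts, in order: both aryl ether C–O bonds of the dioxane (ortho-quinone + guaia-1(5),3,11-triene); the C6=C7 unsaturation; C8–C14 together with C9–C10 (one cationic bicyclisation); C9–C11 (Negishi coupling); C16–C17 (anionic oxy-Cope shift, C14–C21 restored); the cage into a masked ortho-benzoquinone and an acrylamide.
- Enabling feature: rings D and E are cis-fused and hold the quaternary carbons C13, C17 and C20. An added C14–C21 bond turns them into a bicyclo[2.2.2]oct-5-ene (bridgeheads C18, C21) whose methyl-bearing alkene carbon is C17, so a vinyl carbinol at C14 is a 1,5-diene set up for a [3,3] shift.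
- Forward ring order: ring E inside the cage (Diels–Alder), ring D (oxy-Cope), rings C and B onto aryl ring A (bicyclisation), dioxane ring last (hetero-Diels–Alder). The hydroazulene is built separately from (S)-carvone by ring expansion and ring-closing metathesis.
- Stereochemistry: C18/C21 from a camphorsultam acrylamide; C13, C20 and the C14 vinyl group from attack on the alkene side of the cage; C17 cis to H-18 from the boat [3,3] shift; C8, C9, C14 from chair-like anti addition across an E-alkene; C7′, C10′ from (S)-carvone and an ene-reductase; C3′, C4′ from cycloaddition anti to the C10′ methyl.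

Key step: step 10

Remark: friedelane numbering is used for the triterpenoid and primed guaiane numbering for the sesquiterpenoid. Centres that a later step erases (C20 in 6–11, C13 in 9, C11 in 21, C14 in 35, C5′ in 42) are drawn as the expected epimer or left open.

Assumption: under non-chelating conditions the (2S)-sultam directs the diene to the Cα si face of 3; the antipodal sultam would be taken otherwise.

**Route**

Step 1
Reactants: 1 (2S)-bornane-10,2-sultam; 2 acryloyl chloride
Product: 3 N-acryloyl-(2S)-bornane-10,2-sultam
Conditions: NaH, toluene, 0 °C to rt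
Reagents that add atoms: none
Why: N-acylation of the sultam sodium salt by the acid chloride (amide formation); no stereocentre is formed.

Step 2
Reactants: 4 creosol; 3 N-acryloyl-(2S)-bornane-10,2-sultam
Product: 6 endo cage imide, via masked ortho-benzoquinone 5 (not isolated)
Conditions: PhI(OAc)2 (1.1 equiv), 3 (3 equiv, excess recovered), MeOH/CH2Cl2, slow addition of 4, 0 to 40 °C; crystallisation
Reagents that add atoms: methanol (CO)
Why: Oxidative dearomatisation in methanol gives the dimethyl-ketal dienone, which is trapped at once in a Diels–Alder reaction; the acyl-bearing carbon should bond to the diene terminus next to the ketone (ortho rule, reinforced by the para-directing methyl), the acyl group should sit endo, and the sultam should fix the face of the acrylamide and hence the bridgeheads C18 and C21, the required diastereomer being purified by crystallisation.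

Step 3
Reactants: 6 endo cage imide
Product: 7 cage ketal methyl ester
Conditions: NaOMe (1.2 equiv), MeOH/THF, 0 °C; AcOH quench
Reagents that add atoms: sodium methoxide ([Na+].C[O-])
Why: Methanolysis of the activated N-acyl sultam (acyl transfer) frees the auxiliary for reuse; any epimerisation at C20 is harmless because this centre is rebuilt in step 7.

Step 4
Reactants: 7 cage ketal methyl ester
Product: 8 cage keto ester with C13 methylene
Conditions: SmI2 (5 equiv), THF/MeOH, 0 °C to rt
Reagents that add atoms: none
Why: Reductive cleavage of the alpha-alkoxy ketone by SmI2 (ketyl formation and beta-elimination, twice) removes both methoxy groups while the ester and the isolated alkene stay untouched; no stereocentre is formed.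

Step 5
Reactants: 8 cage keto ester with C13 methylene
Product: 9 C13-methyl cage keto ester
Conditions: LDA (1.05 equiv), THF, −78 °C; MeI
Reagents that add atoms: iodomethane (CI)
Why: Kinetic enolate alkylation; only C13 can enolise because C21 is a bridgehead and the ketone is more acidic than the ester, and the C13 centre formed here becomes planar again in step 6.

Step 6
Reactants: 9 C13-methyl cage keto ester; 10 allyl bromide
Product: 11 C13-allyl C13-methyl cage keto ester
Conditions: KHMDS, THF, −78 °C; 10, to −20 °C
Reagents that add atoms: none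
Why: Enolate allylation builds quaternary C13; the electrophile should approach from the etheno-bridge side, since the ethano bridge projects a hydrogen over the other face, so allyl ends syn to the alkene and the C27 methyl points to the C19–C20 bridge (13α-methyl of the target).

Step 7
Reactants: 11 C13-allyl C13-methyl cage keto ester
Product: 12 C20-methyl cage keto ester
Conditions: LDA, THF, −78 °C; MeI, to −40 °C
Reagents that add atoms: iodomethane (CI)
Why: Ester enolate alkylation (the ketone can no longer enolise); MeI should reach C20 from the alkene side, away from the cleft crowded by the C13 substituents, which puts the new methyl syn to the alkene and the ester toward C14 (20β-methyl, 20α-ester).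

Step 8
Reactants: 12 C20-methyl cage keto ester; 13 vinylmagnesium bromide
Product: 15 vinyl cage lactone, via bromomagnesium alkoxide 14 (not isolated)
Conditions: CeCl3, THF, −78 °C to rt
Reagents that add atoms: none
Why: CeCl3-mediated 1,2-addition to the non-enolisable ketone should come from the alkene side because the C20 ester covers the other face, so vinyl sits syn to the etheno bridge; the alkoxide then closes onto the nearby ester (lactonisation), which would confirm the relative configuration and gives a neutral, purifiable compound (any open hydroxy ester converges in step 9).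

Step 9
Reactants: 15 vinyl cage lactone
Product: 16 potassium salt of the vinyl carbinol acid
Conditions: KOH (1.05 equiv), MeOH/H2O, 60 °C; evaporate, toluene azeotrope, vacuum
Reagents that add atoms: potassium hydroxide ([K+].[OH-])
Why: Saponification of the strained lactone gives the hydroxy carboxylate; as a carboxylate the C29 group can no longer acylate the C14 oxygen in the next step.

Step 10
Reactants: 16 potassium salt of the vinyl carbinol acid
Product: 19 cis-decalone acid, via dipotassium alkoxide carboxylate 17 (not isolated), via dipotassium enolate carboxylate 18 (not isolated)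
Conditions: KH (1.5 equiv), 18-crown-6 (2.2 equiv), THF, 0 °C to rt; then 1 M HCl, 0 °C
Reagents that add atoms: none
Why: KH converts the C14 carbinol into the potassium alkoxide 17, whose oxyanion weakens the adjacent C14–C21 bond and drives a concerted [3,3]-sigmatropic shift of the 3-oxido-1,5-diene C16=C15–C14(O−)–C21–C22=C17 to the enolate 18, which is protonated to the ketone on work-up. The closest known reaction type is the anionic oxy-Cope rearrangement of 2-vinylbicyclo[2.2.2]oct-5-en-2-ols made from masked ortho-benzoquinone cycloadducts, which gives cis-decalins with angular methyl groups. Ring D closes by suprafacial C16–C17 bond formation inside the six-centre boat transition state that the cage imposes, while cleavage of C14–C21 releases ring E from the bicycle. The new quaternary centre C17 is controlled by the cage, because C16 can reach only the alkene face turned toward the C13–C14 bridge; the angular methyl is therefore cis to H-18, and C13, C18 and C20 pass through unchanged. The step needs the vinyl group syn to the etheno bridge and a free oxyanion: the first is secured by the alkene-side addition of step 8, the second by carrying C29 as a carboxylate, which cannot trap the alkoxide as a lactone.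

Step 11
Reactants: 19 cis-decalone acid
Product: 20 cis-decalone methyl ester
Conditions: TMSCHN2, MeOH/toluene, 0 °C
Reagents that add atoms: trimethylsilyldiazomethane (C[Si](C)(C)C=[N+]=[N-])
Why: Esterification of the carboxylic acid by O-methylation with a diazoalkane; ketone and alkenes are inert and no stereocentre is touched.

Step 12
Reactants: 20 cis-decalone methyl ester
Product: 23 primary alcohol, via diol 21 (not isolated), via aldehyde 22 (not isolated)
Conditions: OsO4 (2 mol %), NMO, acetone/H2O, 0 °C; NaIO4, rt; then NaBH4, MeOH, −30 °C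
Reagents that add atoms: N-methylmorpholine N-oxide (C[N+]1([O-])CCOCC1)
Why: Catalytic dihydroxylation and periodate cleavage (Lemieux–Johnson oxidation) followed by borohydride reduction of the aldehyde; the monosubstituted alkene should react while the ring E alkene, flanked by two quaternary carbons, and the hindered ketone are left.

Step 13
Reactants: 23 primary alcohol
Product: 24 ring E saturated alcohol
Conditions: H2 (4 atm), Pd/C, EtOAc, rt
Reagents that add atoms: none
Why: Heterogeneous hydrogenation of the cis-disubstituted ring E alkene; ketone and ester are not reduced over Pd/C and no stereocentre is formed.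

Step 14
Reactants: 24 ring E saturated alcohol
Product: 25 primary iodide
Conditions: I2, PPh3, imidazole, CH2Cl2, 0 °C to rt
Reagents that add atoms: iodine (II)
Why: Appel iodination of the primary alcohol; the open hydroxy ketone reacts even if a hemiketal is in equilibrium with it.

Step 15
Reactants: 26 2,3-dimethoxytoluene
Product: 27 benzylic bromide
Conditions: (CH2O)n, HBr (33 % in AcOH), rt
Reagents that add atoms: paraformaldehyde (C=O); hydrogen bromide (Br)
Why: Electrophilic bromomethylation (Blanc-type) should occur para to the methoxy group that is not flanked by the methyl and ortho to the methyl, the most activated free position.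

Step 16
Reactants: 28 2-butyne; 27 benzylic bromide
Product: 30 aryl pentyne, via but-2-ynyllithium 29 (not isolated)
Conditions: n-BuLi, TMEDA, THF, −78 to 0 °C; then 27, −78 °C to rt
Reagents that add atoms: none
Why: Propargylic lithiation of 2-butyne and SN2 alkylation by the benzylic bromide at the propargylic terminus give the internal alkyne that holds C6–C9 and C25.

Step 17
Reactants: 30 aryl pentyne
Product: 32 E-vinyl iodide, via alkenylzirconocene chloride 31 (not isolated)
Conditions: Cp2Zr(H)Cl (2.2 equiv), THF, 50 °C; then I2, 0 °C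
Reagents that add atoms: iodine (II)
Why: Hydrozirconation is a syn addition and, with excess hydride under equilibration, should place zirconium on the less hindered methyl-bearing carbon; iodinolysis with retention gives the iodide trans to the arylethyl chain.

Step 18
Reactants: 25 primary iodide; 32 E-vinyl iodide
Product: 34 coupled keto ester, via alkylzinc iodide 33 (not isolated)
Conditions: Zn dust, LiCl, THF, 40 °C; then 32, Pd2(dba)3 (2.5 mol %), SPhos (10 mol %), THF/NMP, rt to 40 °C
Reagents that add atoms: none
Why: Negishi sp3–sp2 coupling; the alkylzinc reagent tolerates ketone and ester, and the coupling keeps the alkene geometry, so C11 ends trans to C7 (E-alkene C8=C9).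

Step 19
Reactants: 34 coupled keto ester
Product: 35 tertiary alcohol
Conditions: MeMgBr, CeCl3, THF, −78 to 0 °C
Reagents that add atoms: methylmagnesium bromide (C[Mg]Br)
Why: CeCl3-mediated 1,2-addition of the methyl nucleophile to the C14 ketone (the neopentyl-type ester is not attacked at low temperature); the carbinol configuration is irrelevant because C14 is ionised next.

Step 20
Reactants: 35 tertiary alcohol
Product: 36 pentacyclic dimethyl ether
Conditions: SnCl4 (2 equiv), CH2Cl2, −78 to −30 °C; aq. NaHCO3
Reagents that add atoms: none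
Why: Ionisation gives the C14 cation, which is captured by the E-trisubstituted alkene and then by the arene para to a methoxy group (cationic polyene bicyclisation ending in Friedel–Crafts alkylation, two 6-endo closures); chair-like folding with the C12 tether equatorial on ring D and anti addition across the E-alkene should set 14β-methyl, 8α-H and 9β-methyl.

Step 21
Reactants: 36 pentacyclic dimethyl ether
Product: 37 C6=C7 styrene
Conditions: DDQ (1.1 equiv), dioxane, 90 °C
Reagents that add atoms: none
Why: Benzylic dehydrogenation by hydride abstraction from C6 (para to the C2 methoxy group) and loss of H-7; C8 keeps its hydrogen and configuration.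

Step 22
Reactants: 37 C6=C7 styrene
Product: 38 catechol
Conditions: BBr3 (3 equiv), CH2Cl2, −78 to −20 °C; aq. NaHCO3
Reagents that add atoms: none
Why: Lewis-acid cleavage of the two aryl methyl ethers; at low temperature the methyl ester and the styrene should survive.

Step 23
Reactants: 39 (S)-carvone
Product: 40 (2R,5S)-dihydrocarvone
Conditions: ene-reductase OYE1, NADP+ (cat.), glucose dehydrogenase, D-glucose, phosphate buffer pH 7, 30 °C
Reagents that add atoms: none
Why: Enzymatic conjugate reduction of the enone; hydride goes to the beta carbon and the enzyme protonates the alpha carbon to give the 2R centre (future C10′), cis to the isopropenyl group, while C5 (future C7′) comes from carvone.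

Step 24
Reactants: 40 (2R,5S)-dihydrocarvone; 41 ethyl diazoacetate
Product: 42 cycloheptanone keto ester
Conditions: BF3·OEt2, Et2O, 0 °C
Reagents that add atoms: none
Why: Lewis-acid-promoted ring expansion of the ketone by the diazo ester (Büchner–Curtius–Schlotterbeck type); the less substituted methylene migrates, so the ester carbon (future C4′) lands on C5′ and the C10′ centre is not touched.

Step 25
Reactants: 42 cycloheptanone keto ester
Product: 43 enol triflate
Conditions: NaH, THF, 0 °C; PhNTf2
Reagents that add atoms: N-phenylbis(trifluoromethanesulfonimide) (O=S(=O)(N(c1ccccc1)S(=O)(=O)C(F)(F)F)C(F)(F)F)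
Why: O-sulfonylation of the keto ester enolate fixes the C1′=C5′ double bond; NaH removes only the proton between the carbonyls, so C10′ cannot epimerise.

Step 26
Reactants: 43 enol triflate
Product: 44 allyl enoate
Conditions: allylSnBu3, Pd(PPh3)4 (5 mol %), LiCl, THF, 65 °C
Reagents that add atoms: allyltributylstannane (C=CC[Sn](CCCC)(CCCC)CCCC)
Why: Stille coupling of the vinyl triflate puts C2′ and C3′ on C1′; no stereocentre is involved.

Step 27
Reactants: 44 allyl enoate
Product: 45 tertiary allylic alcohol
Conditions: MeLi (2.5 equiv), CeCl3, THF, −78 °C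
Reagents that add atoms: methyllithium ([Li]C)
Why: Double 1,2-addition to the ester gives the dimethyl carbinol (C4′ with the C15′ methyl); CeCl3 lowers the basicity so that the doubly allylic C2′ hydrogens are not removed.

Step 28
Reactants: 45 tertiary allylic alcohol
Product: 46 triene
Conditions: methyl N-(triethylammoniosulfonyl)carbamate, benzene, 50 °C
Reagents that add atoms: none
Why: Burgess dehydration is a syn elimination through the sulfamate ester, and the only hydrogens beta to C4′ are on the methyl groups, so the isopropenyl diene should form without touching C10′.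

Step 29
Reactants: 46 triene
Product: 47 (7S,10R)-guaia-1(5),3,11-triene
Conditions: second-generation Grubbs catalyst RuCl2(=CHPh)(H2IMes)(PCy3) (5 mol %), CH2Cl2 (0.01 M), 40 °C; used at once
Reagents that add atoms: none
Why: Ring-closing metathesis between the allyl alkene and the conjugated isopropenyl group closes the five-membered ring with the C3′=C4′ bond in a defined position; closure onto the remote C7′ isopropenyl would need a bridgehead alkene and should not compete.

Step 30
Reactants: 38 catechol; 47 (7S,10R)-guaia-1(5),3,11-triene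
Product: 49 CNP0304573.1, via ortho-quinone 48 (not isolated)
Conditions: Ag2O (3 equiv), Na2SO4, CH2Cl2, 0 °C, dark; then 47 (2 equiv), −20 °C to rt
Reagents that add atoms: none
Why: Ag2O oxidises the catechol to the ortho-quinone, which adds as an electron-poor heterodiene to the C3′=C4′ bond of the cyclopentadiene (inverse-electron-demand hetero-Diels–Alder reaction); suprafacial addition makes the dioxane fusion cis, approach anti to the C10′ methyl and C7′ isopropenyl groups should set C3′ and C4′, and bonding of quaternary C4′ to the less hindered O-2, away from the aryl methyl, gives the regiochemistry of the target.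

**Compound list**

1 | (2S)-bornane-10,2-sultam (camphorsultam, N exo at C2) | N1[C@H]2C[C@@H]3CC[C@@]2(CS1(=O)=O)C3(C)C | starting material
2 | acryloyl chloride | C=CC(=O)Cl | starting material
3 | N-acryloyl-(2S)-bornane-10,2-sultam | C=CC(=O)N1[C@H]2C[C@@H]3CC[C@@]2(CS1(=O)=O)C3(C)C | intermediate
4 | creosol (2-methoxy-4-methylphenol) | COc1cc(C)ccc1O | starting material
5 | 6,6-dimethoxy-4-methylcyclohexa-2,4-dien-1-one (masked ortho-benzoquinone, not isolated) | COC1(OC)C=C(C)C=CC1=O | intermediate
6 | N-[endo-8,8-dimethoxy-5-methyl-7-oxobicyclo[2.2.2]oct-5-ene-2-carbonyl]-(2S)-bornane-10,2-sultam; cage C1 = C21, C2 = C20 (acyl syn to the C5=C6 bridge), C3 = C19, C4 = C18, C5 = C17, C6 = C22, C7 = C14, C8 = C13 | COC1(OC)[C@@H]2C[C@@H](C(=O)N3[C@H]4C[C@@H]5CC[C@@]4(CS3(=O)=O)C5(C)C)[C@@H](C=C2C)C1=O | intermediate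
7 | methyl endo-8,8-dimethoxy-5-methyl-7-oxobicyclo[2.2.2]oct-5-ene-2-carboxylate (cage configuration as in 6) | COC1(OC)[C@@H]2C[C@@H](C(=O)OC)[C@@H](C=C2C)C1=O | intermediate
8 | methyl endo-5-methyl-7-oxobicyclo[2.2.2]oct-5-ene-2-carboxylate | C1[C@@H]2C[C@@H](C(=O)OC)[C@@H](C=C2C)C1=O | intermediate
9 | methyl endo-5,8-dimethyl-7-oxobicyclo[2.2.2]oct-5-ene-2-carboxylate (8-methyl syn to the C5=C6 bridge) | C[C@H]1[C@@H]2C[C@@H](C(=O)OC)[C@@H](C=C2C)C1=O | intermediate
10 | allyl bromide | C=CCBr | starting material
11 | methyl endo-8-allyl-5,8-dimethyl-7-oxobicyclo[2.2.2]oct-5-ene-2-carboxylate (allyl syn to the C5=C6 bridge, 8-methyl toward the C2–C3 bridge) | C=CC[C@@]1(C)[C@@H]2C[C@@H](C(=O)OC)[C@@H](C=C2C)C1=O | intermediate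
12 | methyl 8-allyl-2,5,8-trimethyl-7-oxobicyclo[2.2.2]oct-5-ene-2-carboxylate (2-methyl syn to the C5=C6 bridge, ester toward the C7 carbonyl) | C=CC[C@@]1(C)[C@@H]2C[C@](C)(C(=O)OC)[C@@H](C=C2C)C1=O | intermediate
13 | vinylmagnesium bromide | C=C[Mg]Br | starting material
14 | bromomagnesium alkoxide of methyl 8-allyl-7-hydroxy-2,5,8-trimethyl-7-vinylbicyclo[2.2.2]oct-5-ene-2-carboxylate (vinyl syn to the C5=C6 bridge; not isolated) | C=CC[C@@]1(C)[C@@H]2C[C@](C)(C(=O)OC)[C@@H](C=C2C)[C@@]1(O[Mg]Br)C=C | intermediate
15 | gamma-lactone between the C7 oxygen and the C2 carboxyl of 8-allyl-7-hydroxy-2,5,8-trimethyl-7-vinylbicyclo[2.2.2]oct-5-ene-2-carboxylic acid | C=CC[C@@]1(C)[C@@H]2C[C@]3(C)C(=O)O[C@@]1(C=C)[C@@H]3C=C2C | intermediate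
16 | potassium 8-allyl-7-hydroxy-2,5,8-trimethyl-7-vinylbicyclo[2.2.2]oct-5-ene-2-carboxylate (vinyl, allyl and 2-methyl syn to the C5=C6 bridge; C7 = C14, C8 = C13) | C=CC[C@@]1(C)[C@@H]2C[C@](C)(C(=O)[O-])[C@@H](C=C2C)[C@@]1(O)C=C.[K+] | intermediate
17 | dipotassium alkoxide carboxylate of 16 (not isolated) | C=CC[C@@]1(C)[C@@H]2C[C@](C)(C(=O)[O-])[C@@H](C=C2C)[C@@]1([O-])C=C.[K+].[K+] | intermediate
18 | dipotassium C14 enolate carboxylate of the cis-fused D/E decalin (not isolated) | C=CC[C@@]1(C)[C@@H]2C[C@](C)(C(=O)[O-])C=C[C@]2(C)CC=C1[O-].[K+].[K+] | intermediate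
19 | cis-fused D/E decalin acid: 14-oxo, 13β-allyl, 13α-methyl, 18β-H, 17β-methyl, 20β-methyl, 20α-CO2H, C21=C22 | C=CC[C@@]1(C)[C@@H]2C[C@](C)(C(=O)O)C=C[C@]2(C)CCC1=O | intermediate
20 | methyl ester of 19 | C=CC[C@@]1(C)[C@@H]2C[C@](C)(C(=O)OC)C=C[C@]2(C)CCC1=O | intermediate
21 | 1,2-diol from the allyl group of 20 (carbinol configuration open; not isolated) | OCC(O)C[C@@]1(C)[C@@H]2C[C@](C)(C(=O)OC)C=C[C@]2(C)CCC1=O | intermediate
22 | C11 aldehyde (13β-CH2CHO; not isolated) | O=CC[C@@]1(C)[C@@H]2C[C@](C)(C(=O)OC)C=C[C@]2(C)CCC1=O | intermediate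
23 | C11 primary alcohol (13β-CH2CH2OH), C21=C22 retained | OCC[C@@]1(C)[C@@H]2C[C@](C)(C(=O)OC)C=C[C@]2(C)CCC1=O | intermediate
24 | C11 primary alcohol with saturated ring E | OCC[C@@]1(C)[C@@H]2C[C@](C)(C(=O)OC)CC[C@]2(C)CCC1=O | intermediate
25 | C11 primary iodide (13β-CH2CH2I) | ICC[C@@]1(C)[C@@H]2C[C@](C)(C(=O)OC)CC[C@]2(C)CCC1=O | intermediate
26 | 2,3-dimethoxytoluene | COc1cccc(C)c1OC | starting material
27 | 1-(bromomethyl)-3,4-dimethoxy-2-methylbenzene | COc1ccc(CBr)c(C)c1OC | intermediate
28 | 2-butyne | CC#CC | starting material
29 | but-2-yn-1-yllithium (not isolated) | [Li]CC#CC | intermediate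
30 | 3,4-dimethoxy-2-methyl-1-(pent-3-yn-1-yl)benzene | CC#CCCc1ccc(OC)c(OC)c1C | intermediate
31 | (E)-alkenylzirconocene chloride, Zr on the methyl-bearing carbon and trans to the arylethyl chain (not isolated) | C/C(=C\CCc1ccc(OC)c(OC)c1C)[Zr](Cl)(C1C=CC=C1)C1C=CC=C1 | intermediate
32 | (E)-1-(4-iodopent-3-en-1-yl)-3,4-dimethoxy-2-methylbenzene | C/C(I)=C\CCc1ccc(OC)c(OC)c1C | intermediate
33 | alkylzinc iodide from 25 (not isolated) | I[Zn]CC[C@@]1(C)[C@@H]2C[C@](C)(C(=O)OC)CC[C@]2(C)CCC1=O | intermediate
34 | coupled keto ester: C14 ketone, E-alkene C8=C9 with C9 methyl, 2-(3,4-dimethoxy-2-methylphenyl)ethyl on C8 | COc1ccc(CC/C=C(\C)CC[C@@]2(C)[C@@H]3C[C@](C)(C(=O)OC)CC[C@]3(C)CCC2=O)c(C)c1OC | intermediate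
35 | C14 methyl carbinol of 34 (C14 configuration open) | COc1ccc(CC/C=C(\C)CC[C@@]2(C)[C@@H]3C[C@](C)(C(=O)OC)CC[C@]3(C)CCC2(C)O)c(C)c1OC | intermediate
36 | methyl 2,3-dimethoxy-24-nor-D:A-friedooleana-1,3,5(10)-trien-29-oate (8α-H, 9β-Me, 13α-Me, 14β-Me, 17β-Me, 18β-H, 20β-Me) | COc1cc2c(c(C)c1OC)CC[C@H]3[C@@]2(C)CC[C@@]4(C)[C@@H]5C[C@](C)(C(=O)OC)CC[C@]5(C)CC[C@]34C | intermediate
37 | methyl 2,3-dimethoxy-24-nor-D:A-friedooleana-1,3,5(10),6-tetraen-29-oate | COc1cc2c(c(C)c1OC)C=C[C@H]3[C@@]2(C)CC[C@@]4(C)[C@@H]5C[C@](C)(C(=O)OC)CC[C@]5(C)CC[C@]34C | intermediate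
38 | methyl 2,3-dihydroxy-24-nor-D:A-friedooleana-1,3,5(10),6-tetraen-29-oate | Oc1cc2c(c(C)c1O)C=C[C@H]3[C@@]2(C)CC[C@@]4(C)[C@@H]5C[C@](C)(C(=O)OC)CC[C@]5(C)CC[C@]34C | intermediate
39 | (S)-carvone | CC1=CC[C@@H](CC1=O)C(C)=C | starting material
40 | (2R,5S)-2-methyl-5-(prop-1-en-2-yl)cyclohexan-1-one (cis-dihydrocarvone) | C=C(C)[C@H]1CC[C@@H](C)C(=O)C1 | intermediate
41 | ethyl diazoacetate | CCOC(=O)C=[N+]=[N-] | starting material
42 | ethyl (3R,6S)-3-methyl-2-oxo-6-(prop-1-en-2-yl)cycloheptane-1-carboxylate (C1 open, keto/enol) | C=C(C)[C@H]1CC[C@@H](C)C(=O)C(C(=O)OCC)C1 | intermediate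
43 | ethyl (3R,6S)-3-methyl-6-(prop-1-en-2-yl)-2-(trifluoromethylsulfonyloxy)cyclohept-1-ene-1-carboxylate | C=C(C)[C@H]1CC[C@@H](C)C(OS(=O)(=O)C(F)(F)F)=C(C(=O)OCC)C1 | intermediate
44 | ethyl (3R,6S)-2-allyl-3-methyl-6-(prop-1-en-2-yl)cyclohept-1-ene-1-carboxylate | C=C(C)[C@H]1CC[C@@H](C)C(CC=C)=C(C(=O)OCC)C1 | intermediate
45 | 2-[(3R,6S)-2-allyl-3-methyl-6-(prop-1-en-2-yl)cyclohept-1-en-1-yl]propan-2-ol | C=C(C)[C@H]1CC[C@@H](C)C(CC=C)=C(C(C)(C)O)C1 | intermediate
46 | (3R,6S)-2-allyl-3-methyl-1,6-di(prop-1-en-2-yl)cyclohept-1-ene | C=C(C)[C@H]1CC[C@@H](C)C(CC=C)=C(C(C)=C)C1 | intermediate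
47 | (7S,10R)-guaia-1(5),3,11-triene = (5S,8R)-3,8-dimethyl-5-(prop-1-en-2-yl)-1,4,5,6,7,8-hexahydroazulene | C=C(C)[C@H]1CC[C@@H](C)C2=C(C1)C(C)=CC2 | intermediate
48 | ortho-quinone of 38 (2,3-dioxo, C1=C10, C4=C5, C6=C7, 8α-H; not isolated) | O=C1C=C2C(=C(C)C1=O)C=C[C@H]3[C@@]2(C)CC[C@@]4(C)[C@@H]5C[C@](C)(C(=O)OC)CC[C@]5(C)CC[C@]34C | intermediate
49 | CNP0304573.1 (O-2 on C4′, O-3 on C3′, cis-fused dioxane anti to the C10′ methyl) | C=C(C)[C@H]1CC[C@@H](C)C2=C(C1)[C@@]1(C)Oc3cc4c(c(C)c3O[C@H]1C2)C=C[C@H]1[C@@]4(C)CC[C@@]2(C)[C@@H]3C[C@](C)(C(=O)OC)CC[C@]3(C)CC[C@]12C | target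

**Count**

Total steps: 30. Longest linear sequence: 20 steps (steps 1–14, 18–22 and 30).

**Steps most likely to fail**

1. Step 30.
- What may go wrong: the extended ortho-quinone may tautomerise toward C8 into the quinone methide faster than it adds to the diene. It may also add with poor regio- or face selectivity, or the cyclopentadiene may react as a carbon diene at C6=C7.
- Fallback: run the cycloaddition one oxidation level lower. Setting out from 36, BBr3 would give methyl 2,3-dihydroxy-24-nor-D:A-friedooleana-1,3,5(10)-trien-29-oate F1. Ag2O would give its ortho-quinone F2, which has no C6=C7 bond and cannot enolise toward C8. Hetero-Diels–Alder addition of 47 would give the 6,7-dihydro adduct F3. DDQ dehydrogenation at the electron-rich benzylic C6 position, as in step 21, would then rejoin the route at 49.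

2. Step 20.
- What may go wrong: the C14 cation may lose a proton or suffer a 1,2-methyl shift from C13 before the alkene closes on it. The alkene may also add to the wrong face, giving a cis C/D junction.
- Fallback: replace the cation by a tertiary radical. Setting out from 34, Wittig methylenation with Ph3P=CH2 would give the C14 exocyclic alkene F4. Hydrogen-atom transfer from a cobalt hydride (Co(salen) catalyst, PhSiH3, N-fluoro-2,4,6-trimethylpyridinium tetrafluoroborate, hexafluoroisopropanol) would generate the C14 radical, which does not undergo 1,2-alkyl shifts. Addition to the E-alkene, oxidation of the C9 radical to the cation (radical–polar crossover) and Friedel–Crafts closure would rejoin the route at 36.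

3. Step 2.
- What may go wrong: face selectivity under the uncatalysed conditions may be low, the diastereomers may be hard to separate, or dimerisation of the dienone may outrun cycloaddition with only three equivalents of the acrylamide.
- Fallback: resolution in place of the auxiliary. Setting out from 4, oxidation with PhI(OAc)2 in methanol with a large excess of methyl acrylate would give racemic methyl endo-8,8-dimethoxy-5-methyl-7-oxobicyclo[2.2.2]oct-5-ene-2-carboxylate F5. LiOH would give the racemic acid F6. Crystallisation with 1-phenylethylamine (antipode chosen so that the wanted salt crystallises first) would give the 1-phenylethylammonium salt F7 of the required enantiomer. Acidification and TMSCHN2 would rejoin the route at 7.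

**Further compounds**

F1 | step 30 | methyl 2,3-dihydroxy-24-nor-D:A-friedooleana-1,3,5(10)-trien-29-oate | Oc1cc2c(c(C)c1O)CC[C@H]3[C@@]2(C)CC[C@@]4(C)[C@@H]5C[C@](C)(C(=O)OC)CC[C@]5(C)CC[C@]34C
F2 | step 30 | ortho-quinone of F1 (ring B saturated) | O=C1C=C2C(=C(C)C1=O)CC[C@H]3[C@@]2(C)CC[C@@]4(C)[C@@H]5C[C@](C)(C(=O)OC)CC[C@]5(C)CC[C@]34C
F3 | step 30 | 6,7-dihydro derivative of 49 | C=C(C)[C@H]1CC[C@@H](C)C2=C(C1)[C@@]1(C)Oc3cc4c(c(C)c3O[C@H]1C2)CC[C@H]1[C@@]4(C)CC[C@@]2(C)[C@@H]3C[C@](C)(C(=O)OC)CC[C@]3(C)CC[C@]12C
F4 | step 20 | C14 exocyclic methylene analogue of 34 | COc1ccc(CC/C=C(\C)CC[C@@]2(C)[C@@H]3C[C@](C)(C(=O)OC)CC[C@]3(C)CCC2=C)c(C)c1OC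
F5 | step 2 | racemic methyl endo-8,8-dimethoxy-5-methyl-7-oxobicyclo[2.2.2]oct-5-ene-2-carboxylate | COC(=O)C1CC2C(C)=CC1C(=O)C2(OC)OC
F6 | step 2 | racemic endo-8,8-dimethoxy-5-methyl-7-oxobicyclo[2.2.2]oct-5-ene-2-carboxylic acid | OC(=O)C1CC2C(C)=CC1C(=O)C2(OC)OC
F7 | step 2 | 1-phenylethylammonium salt of the acid with the cage configuration of 7 (one amine enantiomer, its configuration not encoded in the SMILES) | COC1(OC)[C@@H]2C[C@@H](C(=O)[O-])[C@@H](C=C2C)C1=O.CC([NH3+])c1ccccc1
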